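**Retrosynthetic overview**
1. Target 27 ⇐ 26 (removal of two O‑benzyl groups) ⇐ C3–CH2Ar bond: lithium enolate of (R)‑β‑benzyl lactone 24 plus benzyl bromide 8, a late trans‑selective union of the two aryl halves.
2. 24 ⇐ 23 (decarboxylation) ⇐ homoconjugate opening of the cyclopropane‑fused lactone 21 by the aryl Grignard reagent from 15 under CuI catalysis.
3. 21 ⇐ dimethyl malonate 17 + (R)‑epichlorohydrin 18 (the only source of chirality); 15 ⇐ resorcinol 9; 8 ⇐ catechol 1.
4. Ring order: cyclopropane and γ‑lactone are formed together in 21, the cyclopropane is then opened, and the lactone is carried to the end; both benzene rings are bought.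

Assumption: the target is read as the trans‑(3R,4R) lactone; methylating, benzylating and brominating agents, DMF, H2O2 and methanol are treated as reagents.

**Branch A – benzyl bromide 8**

Step 1
Reactants: 1 catechol
Product: 2 guaiacol (2‑methoxyphenol)
Conditions: MeI (1.0 equiv), K2CO3 (1.0 equiv), acetone, reflux
Reagents that add atoms: iodomethane, CI
Why: Williamson O‑methylation of the catechol monoanion with limiting MeI stops mainly at the monoether, and neutral veratrole and water‑soluble catechol are removed by acid–base extraction.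

Step 2
Reactants: 2 guaiacol
Product: 3 4‑bromo‑2‑methoxyphenol
Conditions: NBS (1.0 equiv), MeCN, 0 °C to rt
Reagents that add atoms: N‑bromosuccinimide, O=C1CCC(=O)N1Br
Why: Electrophilic aromatic bromination in which the free OH is the stronger director, so bromine enters para to it.

Step 3
Reactants: 3 4‑bromo‑2‑methoxyphenol
Product: 4 1‑(benzyloxy)‑4‑bromo‑2‑methoxybenzene
Conditions: BnBr, K2CO3, DMF, rt
Reagents that add atoms: benzyl bromide, BrCc1ccccc1
Why: Williamson etherification protects the phenol as a benzyl ether that survives organolithium, hydride, PBr3 and enolate chemistry and is removed by hydrogenolysis at the end.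

Step 4
Reactants: 4 1‑(benzyloxy)‑4‑bromo‑2‑methoxybenzene
Product: 6 4‑(benzyloxy)‑3‑methoxybenzaldehyde, via aryllithium 5 (not isolated)
Conditions: n‑BuLi, THF, −78 °C; DMF, −78 to 0 °C; 1 M HCl
Reagents that add atoms: N,N‑dimethylformamide, CN(C)C=O
Why: Fast bromine–lithium exchange followed by formylation of the aryllithium with DMF fixes the one‑carbon unit exactly where bromine stood.

Step 5
Reactants: 6 4‑(benzyloxy)‑3‑methoxybenzaldehyde
Product: 7 [4‑(benzyloxy)‑3‑methoxyphenyl]methanol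
Conditions: NaBH4, MeOH/THF, 0 °C
Reagents that add atoms: none
Why: Chemoselective borohydride reduction of the aldehyde leaves the aryl ethers untouched.

Step 6
Reactants: 7 [4‑(benzyloxy)‑3‑methoxyphenyl]methanol
Product: 8 1‑(benzyloxy)‑4‑(bromomethyl)‑2‑methoxybenzene
Conditions: PBr3 (0.4 equiv), Et2O, 0 °C
Reagents that add atoms: phosphorus tribromide, BrP(Br)Br
Why: Conversion of the benzylic alcohol to the bromide through its phosphite ester (SN2) is fast for an electron‑rich benzylic alcohol; the bromide is used fresh.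

**Branch B – aryl bromide 15**

Step 7
Reactants: 9 resorcinol
Product: 10 1,3‑dimethoxybenzene
Conditions: Me2SO4 (2.2 equiv), K2CO3, acetone, reflux
Reagents that add atoms: dimethyl sulfate, COS(=O)(=O)OC
Why: Exhaustive Williamson O‑methylation of both phenols.

Step 8
Reactants: 10 1,3‑dimethoxybenzene
Product: 13 2,6‑dimethoxyphenol, via aryllithium 11 (not isolated), via lithium arylborate 12 (not isolated)
Conditions: n‑BuLi, THF, 0 °C to rt; B(OMe)3, −78 °C to rt; AcOH, 30% H2O2, 0 °C to rt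
Reagents that add atoms: hydrogen peroxide, OO
Why: Directed ortho‑metalation occurs at C2 between the two methoxy groups, and borylation followed by peroxide oxidation of the C–B bond installs the third oxygen there.

Step 9
Reactants: 13 2,6‑dimethoxyphenol
Product: 14 4‑bromo‑2,6‑dimethoxyphenol
Conditions: NBS (1.0 equiv), NaH (5 mol%), CHCl3, −45 °C
Reagents that add atoms: N‑bromosuccinimide, O=C1CCC(=O)N1Br
Why: Electrophilic bromination through the phenoxide at low temperature is steered para to oxygen (C4) and away from the methoxy‑activated C3.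

Step 10
Reactants: 14 4‑bromo‑2,6‑dimethoxyphenol
Product: 15 2‑(benzyloxy)‑5‑bromo‑1,3‑dimethoxybenzene
Conditions: BnBr, K2CO3, DMF, 60 °C
Reagents that add atoms: benzyl bromide, BrCc1ccccc1
Why: Williamson benzylation of the hindered phenol gives a Grignard‑compatible protecting group.

**Branch C – chiral cyclopropane lactone 21**

Step 11
Reactants: 16 malonic acid
Product: 17 dimethyl malonate
Conditions: MeOH, H2SO4 (cat.), reflux
Reagents that add atoms: methanol, CO
Why: Fischer esterification driven by excess methanol.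

Step 12
Reactants: 17 dimethyl malonate; 18 (R)‑epichlorohydrin
Product: 21 methyl (1S,5R)‑2‑oxo‑3‑oxabicyclo[3.1.0]hexane‑1‑carboxylate, via epoxy malonate 19 (not isolated), via cyclopropylcarbinol diester 20 (not isolated)
Conditions: NaOMe (1.0 equiv), MeOH, 0 °C to rt, then reflux
Reagents that add atoms: none
Why: In this tandem SN2 alkylation/cyclopropanation/lactonisation the malonate opens the epoxide at CH2, the alkoxide recloses onto CH2Cl to give 19, and 3‑exo‑tet closure with inversion at the stereocentre followed by lactonisation onto the cis ester gives the cis‑fused (1S,5R) lactone, so its configuration comes entirely from 18.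

**Union**

Step 13
Reactants: 15 2‑(benzyloxy)‑5‑bromo‑1,3‑dimethoxybenzene; 21 methyl (1S,5R)‑2‑oxo‑3‑oxabicyclo[3.1.0]hexane‑1‑carboxylate
Product: 23 methyl (3S,4R)‑4‑[4‑(benzyloxy)‑3,5‑dimethoxybenzyl]‑2‑oxooxolane‑3‑carboxylate (trans major; C3 epimerisable), via Grignard reagent 22 (not isolated)
Conditions: Mg, THF, 40 °C (15 to 22, 1.3 equiv); CuI (20 mol%), then 21, THF, −45 to −20 °C; 1 M HCl
Reagents that add atoms: none
Why: Copper‑catalysed homoconjugate addition of the aryl Grignard reagent to the doubly activated cyclopropane occurs at the unhindered CH2, leaving the ring‑fusion CH (future C4, R) untouched and releasing a stabilised malonate‑type enolate.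

Step 14
Reactants: 23 methyl (3S,4R)‑4‑[4‑(benzyloxy)‑3,5‑dimethoxybenzyl]‑2‑oxooxolane‑3‑carboxylate
Product: 24 (4R)‑4‑[4‑(benzyloxy)‑3,5‑dimethoxybenzyl]oxolan‑2‑one
Conditions: LiCl, DMSO/H2O, 140 °C
Reagents that add atoms: none
Why: Krapcho dealkoxycarbonylation removes the activating ester; the C4 stereocentre is not acidic and is retained.

Step 15
Reactants: 24 (4R)‑4‑[4‑(benzyloxy)‑3,5‑dimethoxybenzyl]oxolan‑2‑one; 8 1‑(benzyloxy)‑4‑(bromomethyl)‑2‑methoxybenzene
Product: 26 (3R,4R)‑3‑[4‑(benzyloxy)‑3‑methoxybenzyl]‑4‑[4‑(benzyloxy)‑3,5‑dimethoxybenzyl]oxolan‑2‑one, via lithium enolate 25 (not isolated)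
Conditions: LiN(SiMe3)2 (1.05 equiv), THF, −78 °C; 8, DMPU, −78 to −30 °C
Reagents that add atoms: none
Why: Diastereoselective SN2 alkylation of the kinetic lactone enolate takes place on the face opposite the C4 benzyl group, setting C3 as R (trans).

Step 16
Reactants: 26 (3R,4R)‑3‑[4‑(benzyloxy)‑3‑methoxybenzyl]‑4‑[4‑(benzyloxy)‑3,5‑dimethoxybenzyl]oxolan‑2‑one
Product: 27 (3R,4R)‑3‑(4‑hydroxy‑3‑methoxybenzyl)‑4‑(4‑hydroxy‑3,5‑dimethoxybenzyl)oxolan‑2‑one (target)
Conditions: H2 (1 atm), 10% Pd/C, EtOAc/EtOH, rt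
Reagents that add atoms: none
Why: Catalytic hydrogenolysis cleaves both benzyl ethers under neutral conditions that touch neither the lactone nor the two stereocentres.

**Compound list**
1 | catechol (benzene‑1,2‑diol) | Oc1ccccc1O | starting material
2 | guaiacol (2‑methoxyphenol) | COc1ccccc1O | intermediate
3 | 4‑bromo‑2‑methoxyphenol | COc1cc(Br)ccc1O | intermediate
4 | 1‑(benzyloxy)‑4‑bromo‑2‑methoxybenzene | COc1cc(Br)ccc1OCc1ccccc1 | intermediate
5 | [4‑(benzyloxy)‑3‑methoxyphenyl]lithium | [Li]c1ccc(OCc2ccccc2)c(OC)c1 | intermediate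
6 | 4‑(benzyloxy)‑3‑methoxybenzaldehyde | COc1cc(C=O)ccc1OCc1ccccc1 | intermediate
7 | [4‑(benzyloxy)‑3‑methoxyphenyl]methanol | COc1cc(CO)ccc1OCc1ccccc1 | intermediate
8 | 1‑(benzyloxy)‑4‑(bromomethyl)‑2‑methoxybenzene | COc1cc(CBr)ccc1OCc1ccccc1 | intermediate
9 | resorcinol (benzene‑1,3‑diol) | Oc1cccc(O)c1 | starting material
10 | 1,3‑dimethoxybenzene | COc1cccc(OC)c1 | intermediate
11 | (2,6‑dimethoxyphenyl)lithium | [Li]c1c(OC)cccc1OC | intermediate
12 | lithium (2,6‑dimethoxyphenyl)trimethoxyborate | [Li+].CO[B-](OC)(OC)c1c(OC)cccc1OC | intermediate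
13 | 2,6‑dimethoxyphenol | COc1cccc(OC)c1O | intermediate
14 | 4‑bromo‑2,6‑dimethoxyphenol | COc1cc(Br)cc(OC)c1O | intermediate
15 | 2‑(benzyloxy)‑5‑bromo‑1,3‑dimethoxybenzene | COc1cc(Br)cc(OC)c1OCc1ccccc1 | intermediate
16 | malonic acid | OC(=O)CC(O)=O | starting material
17 | dimethyl malonate | COC(=O)CC(=O)OC | intermediate
18 | (R)‑epichlorohydrin, (2R)‑2‑(chloromethyl)oxirane | ClC[C@H]1CO1 | starting material
19 | dimethyl 2‑{[(2R)‑oxiran‑2‑yl]methyl}propanedioate | COC(=O)C(C[C@@H]1CO1)C(=O)OC | intermediate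
20 | dimethyl (2R)‑2‑(hydroxymethyl)cyclopropane‑1,1‑dicarboxylate, sodium alkoxide | [Na+].COC(=O)C1(C[C@H]1C[O-])C(=O)OC | intermediate
21 | methyl (1S,5R)‑2‑oxo‑3‑oxabicyclo[3.1.0]hexane‑1‑carboxylate | COC(=O)[C@]12C[C@H]1COC2=O | intermediate
22 | [4‑(benzyloxy)‑3,5‑dimethoxyphenyl]magnesium bromide | Br[Mg]c1cc(OC)c(OCc2ccccc2)c(OC)c1 | intermediate
23 | methyl (3S,4R)‑4‑[4‑(benzyloxy)‑3,5‑dimethoxybenzyl]‑2‑oxooxolane‑3‑carboxylate | COC(=O)[C@H]1C(=O)OC[C@@H]1Cc1cc(OC)c(OCc2ccccc2)c(OC)c1 | intermediate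
24 | (4R)‑4‑[4‑(benzyloxy)‑3,5‑dimethoxybenzyl]oxolan‑2‑one | O=C1C[C@@H](Cc2cc(OC)c(OCc3ccccc3)c(OC)c2)CO1 | intermediate
25 | lithium (4R)‑4‑[4‑(benzyloxy)‑3,5‑dimethoxybenzyl]‑4,5‑dihydrofuran‑2‑olate | [Li+].[O-]C1=C[C@@H](Cc2cc(OC)c(OCc3ccccc3)c(OC)c2)CO1 | intermediate
26 | (3R,4R)‑3‑[4‑(benzyloxy)‑3‑methoxybenzyl]‑4‑[4‑(benzyloxy)‑3,5‑dimethoxybenzyl]oxolan‑2‑one | COc1cc(C[C@H]2C(=O)OC[C@@H]2Cc2cc(OC)c(OCc3ccccc3)c(OC)c2)ccc1OCc1ccccc1 | intermediate
27 | (3R,4R)‑3‑(4‑hydroxy‑3‑methoxybenzyl)‑4‑(4‑hydroxy‑3,5‑dimethoxybenzyl)oxolan‑2‑one | COc1cc(C[C@H]2C(=O)OC[C@@H]2Cc2cc(OC)c(O)c(OC)c2)ccc1O | target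

**Step count**
Total steps: 16.
Longest linear sequence: 8 steps (steps 7–10 and 13–16 from resorcinol; equally steps 1–6, 15 and 16 from catechol).

**Three steps most likely to fail, with fallbacks**

Step 9 (C4 against C3 bromination of 13). The fallback replaces electrophilic substitution by sterically governed C–H borylation. It sets out from 13 and comes back to the route at 14. Silylation (TBSCl, imidazole, DMF) gives tert‑butyl(2,6‑dimethoxyphenoxy)dimethylsilane F1. Borylation ([Ir(OMe)(cod)]2, 4,4'‑di‑tert‑butyl‑2,2'‑bipyridine, B2pin2, hexane, 80 °C) attacks the only C–H without an ortho substituent, C4, to give tert‑butyl[2,6‑dimethoxy‑4‑(4,4,5,5‑tetramethyl‑1,3,2‑dioxaborolan‑2‑yl)phenoxy]dimethylsilane F2. Bromodeboronation (CuBr2, MeOH/H2O, 80 °C) gives (4‑bromo‑2,6‑dimethoxyphenoxy)(tert‑butyl)dimethylsilane F3, and TBAF in THF releases 14.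

Step 13 (aryl cuprate opening of 21; competing carbonyl addition or sluggish opening). The fallback builds the benzyl lactone by Stobbe condensation and asymmetric hydrogenation. It sets out from 15 through its Grignard reagent 22 and comes back to the route at 24, bypassing 21 and 23.
- Formylation of 22 with DMF gives 4‑(benzyloxy)‑3,5‑dimethoxybenzaldehyde F4.
- Stobbe condensation (NaOMe, MeOH, reflux) with dimethyl succinate F5 (from succinic anhydride, MeOH, cat. H2SO4) gives (E)‑4‑[4‑(benzyloxy)‑3,5‑dimethoxyphenyl]‑3‑(methoxycarbonyl)but‑3‑enoic acid F6.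
- Asymmetric hydrogenation (H2, MeOH, Et3N, [Rh(cod)2]BF4 with a MOD‑DIOP bisphosphine) gives (3R)‑4‑[4‑(benzyloxy)‑3,5‑dimethoxyphenyl]‑3‑(methoxycarbonyl)butanoic acid F7. I have not fixed which ligand enantiomer gives the (R)‑acid; it is chosen by chiral HPLC against the material from step 14.
- Ester reduction of the potassium carboxylate (CaCl2/NaBH4, EtOH) gives (3R)‑4‑[4‑(benzyloxy)‑3,5‑dimethoxyphenyl]‑3‑(hydroxymethyl)butanoic acid F8, which lactonises on acidification (2 M HCl) to 24.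

Step 15 (enolate benzylation; unstable bromide 8, over‑alkylation or incomplete trans control). The fallback uses an aldol addition followed by hydrogenolysis. It sets out from 24 (as enolate 25) and aldehyde 6, and comes back to the route at 27. Aldol addition at −78 °C in THF gives (3S,4R)‑3‑{[4‑(benzyloxy)‑3‑methoxyphenyl](hydroxy)methyl}‑4‑[4‑(benzyloxy)‑3,5‑dimethoxybenzyl]oxolan‑2‑one F9 (C3/C4 trans, carbinol epimers). H2 with 10% Pd/C in EtOAc/AcOH containing a trace of HClO4 then removes the benzylic hydroxyl and both benzyl ethers in one operation to give 27. Steps 5 and 6 are then not needed.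

**Further compounds**
F1 | step 9 | tert‑butyl(2,6‑dimethoxyphenoxy)dimethylsilane | COc1cccc(OC)c1O[Si](C)(C)C(C)(C)C
F2 | step 9 | tert‑butyl[2,6‑dimethoxy‑4‑(4,4,5,5‑tetramethyl‑1,3,2‑dioxaborolan‑2‑yl)phenoxy]dimethylsilane | COc1cc(B2OC(C)(C)C(C)(C)O2)cc(OC)c1O[Si](C)(C)C(C)(C)C
F3 | step 9 | (4‑bromo‑2,6‑dimethoxyphenoxy)(tert‑butyl)dimethylsilane | COc1cc(Br)cc(OC)c1O[Si](C)(C)C(C)(C)C
F4 | step 13 | 4‑(benzyloxy)‑3,5‑dimethoxybenzaldehyde | COc1cc(C=O)cc(OC)c1OCc1ccccc1
F5 | step 13 | dimethyl succinate | COC(=O)CCC(=O)OC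
F6 | step 13 | (E)‑4‑[4‑(benzyloxy)‑3,5‑dimethoxyphenyl]‑3‑(methoxycarbonyl)but‑3‑enoic acid | OC(=O)C/C(C(=O)OC)=C\c1cc(OC)c(OCc2ccccc2)c(OC)c1
F7 | step 13 | (3R)‑4‑[4‑(benzyloxy)‑3,5‑dimethoxyphenyl]‑3‑(methoxycarbonyl)butanoic acid | COC(=O)[C@@H](CC(O)=O)Cc1cc(OC)c(OCc2ccccc2)c(OC)c1
F8 | step 13 | (3R)‑4‑[4‑(benzyloxy)‑3,5‑dimethoxyphenyl]‑3‑(hydroxymethyl)butanoic acid | OC[C@@H](CC(O)=O)Cc1cc(OC)c(OCc2ccccc2)c(OC)c1
F9 | step 15 | (3S,4R)‑3‑{[4‑(benzyloxy)‑3‑methoxyphenyl](hydroxy)methyl}‑4‑[4‑(benzyloxy)‑3,5‑dimethoxybenzyl]oxolan‑2‑one | COc1cc(C(O)[C@H]2C(=O)OC[C@@H]2Cc2cc(OC)c(OCc3ccccc3)c(OC)c2)ccc1OCc1ccccc1
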